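Ring B (the dihydropyran ring O1–C2–C3–C4–C4a–C8a) is cut twice, at C3–C4 and at O1–C8a, as a formal [3+3] annulation. This exploits that C8a lies between C4a–CH2 and C8–CH3, so the arene half is the ortho-bromobenzyl bromide from symmetrical 4-bromo-3,5-dimethylphenol. The quaternary C2–O1 unit is a 2,2-disubstituted epoxide made by enantioselective methylene transfer to (E)-geranylacetone. In one flask the benzylic Grignard reagent opens the (R)-epoxide at its CH2 group, and the tertiary alkoxide is then O-arylated at the flanked C–Br bond under palladium catalysis, with C2 untouched. Terminal allylic oxidation, oxidation to the acid and desilylation complete the route.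

Key step: step 4

Assumption: (E)-geranylacetone is bought as the single E isomer, and the (R)-BINOL-derived La/Li catalyst is taken to give the (R)-epoxide; if a test run shows the opposite sense of induction, the (S)-BINOL-derived catalyst is used with nothing else changed.

Step 1
Reactants: 1 4-bromo-3,5-dimethylphenol
Product: 2 (4-bromo-3,5-dimethylphenoxy)tri(propan-2-yl)silane
Conditions: TIPSCl, imidazole, DMF, rt
Reagents that add atoms: chlorotri(propan-2-yl)silane, CC(C)[Si](Cl)(C(C)C)C(C)C
Why: Imidazole-mediated O-silylation of the phenol; the bulky silyl ether should withstand radical bromination, the Grignard reagent and tert-butoxide, and is removed by fluoride at the end.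

Step 2
Reactants: 2 (4-bromo-3,5-dimethylphenoxy)tri(propan-2-yl)silane
Product: 3 [4-bromo-3-(bromomethyl)-5-methylphenoxy]tri(propan-2-yl)silane
Conditions: NBS (0.95 equiv), AIBN (5 mol%), PhCF3, 80 °C
Reagents that add atoms: N-bromosuccinimide, O=C1CCC(=O)N1Br
Why: Wohl–Ziegler radical bromination, in which the two methyl groups are equivalent so only the degree of bromination has to be controlled (sub-stoichiometric NBS, recovered 2 recycled), and the silyloxy group is less ring-activating than methoxy, which should disfavour nuclear bromination under non-polar radical conditions.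

Step 3
Reactants: 4 (5E)-6,10-dimethylundeca-5,9-dien-2-one ((E)-geranylacetone)
Product: 5 (2R)-2-[(3E)-4,8-dimethylnona-3,7-dien-1-yl]-2-methyloxirane
Conditions: Me3S(O)I, NaH, THF (ylide pre-formed); then 4, LaLi3[(R)-BINOLate]3 (5 mol%), tris(2,4,6-trimethoxyphenyl)phosphine oxide (5 mol%), 5 Å MS, THF, rt
Reagents that add atoms: trimethylsulfoxonium iodide, C[S+](C)(C)=O.[I-]
Why: Catalytic asymmetric Corey–Chaykovsky epoxidation, in which the La/Li binaphthoxide binds the methyl ketone and directs dimethylsulfoxonium methylide to one carbonyl face (methyl against primary alkyl), setting C2 as R by catalyst control, while the unactivated trisubstituted alkenes are inert to the ylide.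

Step 4
Reactants: 3 [4-bromo-3-(bromomethyl)-5-methylphenoxy]tri(propan-2-yl)silane; 5 (2R)-2-[(3E)-4,8-dimethylnona-3,7-dien-1-yl]-2-methyloxirane
Product: 8 {[(2R)-2-[(3E)-4,8-dimethylnona-3,7-dien-1-yl]-2,8-dimethyl-3,4-dihydro-2H-chromen-6-yl]oxy}tri(propan-2-yl)silane, via benzylic Grignard reagent 6 (not isolated), via bromomagnesium alkoxide 7 (not isolated)
Conditions: Mg, 2-MeTHF, 0 °C; then 5 (1.15 equiv), CuI (10 mol%), THF, −30 → 0 °C; then NaOtBu (1.2 equiv), Pd(OAc)2 (5 mol%), 2-(di-tert-butylphosphino)-1,1'-binaphthyl (6 mol%), toluene, 80 °C (THF distilled off), one flask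
Reagents that add atoms: none
Why: Magnesium inserts selectively into the benzylic C–Br bond of 3 (the aryl C–Br bond is inert at 0 °C) to give 6, the benzylcopper species formed with CuI opens epoxide 5 by SN2 attack at its unsubstituted CH2 group (C3–C4 bond) to give alkoxide 7, and zerovalent palladium then inserts into the flanked aryl C–Br bond, the alkoxide (as its sodium salt after exchange with NaOtBu) displaces bromide on divalent palladium, and C–O reductive elimination forms O1–C8a. The closest known reaction types are the copper-catalysed Grignard opening of 2,2-disubstituted epoxides and the Buchwald-type palladium-catalysed intramolecular etherification of aryl bromides with tertiary alcohols, run here consecutively without work-up as a formal [3+3] annulation. Ring B closes at O1–C8a by reductive elimination from a seven-membered aryl(alkoxo)palladium chelate, formally a 6-exo attack of the C2 alkoxide on C8a. No stereocentre is created: C2 of (R)-5 is carried through with retention because the epoxide is attacked only at CH2 and the C2–O bond is never broken. The step needs regioselective epoxide opening, secured by the quaternary nature of C2 and by copper catalysis at low temperature (which also suppresses Lewis-acid rearrangement of the epoxide), and clean etherification, secured because the tertiary alkoxide has no hydrogen on its carbinol carbon for β-hydride elimination and the two ortho substituents accelerate reductive elimination; since the two methyl groups of 1 are equivalent, no regiochemical question arises on the arene.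

Step 5
Reactants: 8 {[(2R)-2-[(3E)-4,8-dimethylnona-3,7-dien-1-yl]-2,8-dimethyl-3,4-dihydro-2H-chromen-6-yl]oxy}tri(propan-2-yl)silane
Product: 10 (2E,6E)-9-[(2R)-2,8-dimethyl-6-{[tri(propan-2-yl)silyl]oxy}-3,4-dihydro-2H-chromen-2-yl]-2,6-dimethylnona-2,6-dienal, via allylic alcohol 9 (not isolated)
Conditions: SeO2 (0.3 equiv), t-BuOOH, salicylic acid (10 mol%), CH2Cl2, 0 °C → rt; silica plug; then MnO2, CH2Cl2, rt
Reagents that add atoms: selenium dioxide, O=[Se]=O; tert-butyl hydroperoxide, CC(C)(C)OO
Why: SeO2/t-BuOOH allylic oxidation (ene reaction then [2,3]-sigmatropic shift) should attack the less hindered terminal isopropylidene unit at its (E)-methyl group, and MnO2 oxidation of the allylic alcohol then converges the alcohol/aldehyde mixture on the (E)-enal without touching the aryl silyl ether.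

Step 6
Reactants: 10 (2E,6E)-9-[(2R)-2,8-dimethyl-6-{[tri(propan-2-yl)silyl]oxy}-3,4-dihydro-2H-chromen-2-yl]-2,6-dimethylnona-2,6-dienal
Product: 11 (2E,6E)-9-[(2R)-2,8-dimethyl-6-{[tri(propan-2-yl)silyl]oxy}-3,4-dihydro-2H-chromen-2-yl]-2,6-dimethylnona-2,6-dienoic acid
Conditions: NaClO2, NaH2PO4, 2-methyl-2-butene (excess), t-BuOH/H2O, 0 °C → rt
Reagents that add atoms: sodium chlorite, [Na+].[O-]Cl=O
Why: Pinnick oxidation converts the enal into the acid without E/Z isomerisation, and excess 2-methyl-2-butene scavenges HOCl so that the electron-rich arene and the chain alkenes should be spared.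

Step 7
Reactants: 11 (2E,6E)-9-[(2R)-2,8-dimethyl-6-{[tri(propan-2-yl)silyl]oxy}-3,4-dihydro-2H-chromen-2-yl]-2,6-dimethylnona-2,6-dienoic acid
Product: 12 (2E,6E)-9-[(2R)-6-hydroxy-2,8-dimethyl-3,4-dihydro-2H-chromen-2-yl]-2,6-dimethylnona-2,6-dienoic acid (CNP0176653.1)
Conditions: TBAF, AcOH (1:1), THF, 0 °C → rt, under argon
Reagents that add atoms: none
Why: Fluoride-induced cleavage of the aryl Si–O bond (desilylation), buffered with acetic acid so that the oxidation-sensitive chromanol is not held as its phenoxide, should release the target with nothing else in the molecule reacting.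

Compound list

1 | 4-bromo-3,5-dimethylphenol | Cc1cc(O)cc(C)c1Br | starting material
2 | (4-bromo-3,5-dimethylphenoxy)tri(propan-2-yl)silane | Cc1cc(O[Si](C(C)C)(C(C)C)C(C)C)cc(C)c1Br | intermediate
3 | [4-bromo-3-(bromomethyl)-5-methylphenoxy]tri(propan-2-yl)silane | Cc1cc(O[Si](C(C)C)(C(C)C)C(C)C)cc(CBr)c1Br | intermediate
4 | (5E)-6,10-dimethylundeca-5,9-dien-2-one ((E)-geranylacetone) | C/C(=C\CCC(C)=O)CCC=C(C)C | starting material
5 | (2R)-2-[(3E)-4,8-dimethylnona-3,7-dien-1-yl]-2-methyloxirane | C/C(=C\CC[C@]1(C)CO1)CCC=C(C)C | intermediate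
6 | ({2-bromo-3-methyl-5-[tri(propan-2-yl)silyloxy]phenyl}methyl)magnesium bromide (not isolated) | Cc1cc(O[Si](C(C)C)(C(C)C)C(C)C)cc(C[Mg]Br)c1Br | intermediate
7 | bromomagnesium (3R,6E)-1-{2-bromo-3-methyl-5-[tri(propan-2-yl)silyloxy]phenyl}-3,7,11-trimethyldodeca-6,10-dien-3-olate (not isolated) | C/C(=C\CC[C@@](C)(O[Mg]Br)CCc1cc(O[Si](C(C)C)(C(C)C)C(C)C)cc(C)c1Br)CCC=C(C)C | intermediate
8 | {[(2R)-2-[(3E)-4,8-dimethylnona-3,7-dien-1-yl]-2,8-dimethyl-3,4-dihydro-2H-chromen-6-yl]oxy}tri(propan-2-yl)silane | C/C(=C\CC[C@]1(C)CCc2cc(O[Si](C(C)C)(C(C)C)C(C)C)cc(C)c2O1)CCC=C(C)C | intermediate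
9 | (2E,6E)-9-[(2R)-2,8-dimethyl-6-{[tri(propan-2-yl)silyl]oxy}-3,4-dihydro-2H-chromen-2-yl]-2,6-dimethylnona-2,6-dien-1-ol (not isolated) | C/C(=C\CC[C@]1(C)CCc2cc(O[Si](C(C)C)(C(C)C)C(C)C)cc(C)c2O1)CC/C=C(\C)CO | intermediate
10 | (2E,6E)-9-[(2R)-2,8-dimethyl-6-{[tri(propan-2-yl)silyl]oxy}-3,4-dihydro-2H-chromen-2-yl]-2,6-dimethylnona-2,6-dienal | C/C(=C\CC[C@]1(C)CCc2cc(O[Si](C(C)C)(C(C)C)C(C)C)cc(C)c2O1)CC/C=C(\C)C=O | intermediate
11 | (2E,6E)-9-[(2R)-2,8-dimethyl-6-{[tri(propan-2-yl)silyl]oxy}-3,4-dihydro-2H-chromen-2-yl]-2,6-dimethylnona-2,6-dienoic acid | C/C(=C\CC[C@]1(C)CCc2cc(O[Si](C(C)C)(C(C)C)C(C)C)cc(C)c2O1)CC/C=C(\C)C(=O)O | intermediate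
12 | (2E,6E)-9-[(2R)-6-hydroxy-2,8-dimethyl-3,4-dihydro-2H-chromen-2-yl]-2,6-dimethylnona-2,6-dienoic acid | C/C(=C\CC[C@]1(C)CCc2cc(O)cc(C)c2O1)CC/C=C(\C)C(=O)O | target

Total step count: 7. Longest linear sequence: 6 steps (1 → 2 → 3 → 8 → 10 → 11 → 12, that is steps 1, 2, 4, 5, 6 and 7); step 3 is the one-step branch to epoxide 5.

Steps most likely to fail

Step 4. Three processes may go wrong: homocoupling during magnesium insertion; Lewis-acid-induced rearrangement of the epoxide instead of attack at CH2; and, above all, stalling of the palladium stage through inhibition by magnesium and copper salts or slow oxidative addition at the doubly flanked C–Br bond. Fallback: the operation is split. Setting out from 3 and 5, the first two stages are run as before, the mixture is quenched with aqueous NH4Cl, and the tertiary alcohol, (3R,6E)-1-{2-bromo-3-methyl-5-[tri(propan-2-yl)silyloxy]phenyl}-3,7,11-trimethyldodeca-6,10-dien-3-ol F1, is purified. Ring B is then closed in a separate, salt-free operation by copper-mediated Ullmann etherification (CuI, 3,4,7,8-tetramethyl-1,10-phenanthroline, Cs2CO3, toluene, 110 °C), which returns to 8. The same two bonds are made, but with a different metal for the C–O bond and in two operations.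

Step 5. The risk is competing ene oxidation at the internal trisubstituted alkene, over-oxidation, and loss of material to selenium-containing by-products at a late stage. Fallback: the terminal oxygen is installed before the annulation. Setting out from 4, SeO2/t-BuOOH oxidation gives (5E,9E)-11-hydroxy-6,10-dimethylundeca-5,9-dien-2-one F2. This is silylated (TBSCl, imidazole, DMF) to the tert-butyldimethylsilyl ether F3 and epoxidised under the conditions of step 3 to the (R)-epoxide F4. F4 and 3 are joined under the conditions of step 4, through the bromomagnesium alkoxide F5 (formed in the flask), to give the doubly silylated chroman F6. PPTS in MeOH should then cleave only the primary allylic silyl ether and return to 9, from which the MnO2 stage of step 5 leads to 10.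

Step 3. The risk is insufficient discrimination of the two ketone faces (methyl against a primary alkyl chain) and an uncatalysed background methylene transfer, both of which lower the enantiomeric purity that every later compound inherits. Fallback: reagent-controlled Sharpless epoxidation. This branch does not use 4. Purchased geranyl bromide alkylates the dianion of 2-methylprop-2-en-1-ol (n-BuLi, TMEDA, Et2O) to give (5E)-6,10-dimethyl-2-methylideneundeca-5,9-dien-1-ol F7. Ti(OiPr)4, D-(−)-diethyl tartrate and t-BuOOH (4 Å MS, CH2Cl2, −20 °C) epoxidise only the allylic alcohol alkene to {(2R)-2-[(3E)-4,8-dimethylnona-3,7-dien-1-yl]oxiran-2-yl}methanol F8. LiAlH4 in THF delivers hydride to the epoxide CH2 to give (2R,5E)-2,6,10-trimethylundeca-5,9-diene-1,2-diol F9. Selective primary tosylation (TsCl, Et3N, Bu2SnO cat., CH2Cl2) gives the monotosylate F10, and K2CO3 in MeOH closes the epoxide, returning to 5 with C2 fixed by the tartrate.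

Further compounds

F1 | step 4 | (3R,6E)-1-{2-bromo-3-methyl-5-[tri(propan-2-yl)silyloxy]phenyl}-3,7,11-trimethyldodeca-6,10-dien-3-ol | C/C(=C\CC[C@@](C)(O)CCc1cc(O[Si](C(C)C)(C(C)C)C(C)C)cc(C)c1Br)CCC=C(C)C
F2 | step 5 | (5E,9E)-11-hydroxy-6,10-dimethylundeca-5,9-dien-2-one | C/C(=C\CCC(C)=O)CC/C=C(\C)CO
F3 | step 5 | (5E,9E)-11-{[tert-butyl(dimethyl)silyl]oxy}-6,10-dimethylundeca-5,9-dien-2-one | C/C(=C\CCC(C)=O)CC/C=C(\C)CO[Si](C)(C)C(C)(C)C
F4 | step 5 | tert-butyl{[(2E,6E)-2,6-dimethyl-9-[(2R)-2-methyloxiran-2-yl]nona-2,6-dien-1-yl]oxy}dimethylsilane | C/C(=C\CC[C@]1(C)CO1)CC/C=C(\C)CO[Si](C)(C)C(C)(C)C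
F5 | step 5 | bromomagnesium (3R,6E,10E)-1-{2-bromo-3-methyl-5-[tri(propan-2-yl)silyloxy]phenyl}-12-{[tert-butyl(dimethyl)silyl]oxy}-3,7,11-trimethyldodeca-6,10-dien-3-olate | C/C(=C\CC[C@@](C)(O[Mg]Br)CCc1cc(O[Si](C(C)C)(C(C)C)C(C)C)cc(C)c1Br)CC/C=C(\C)CO[Si](C)(C)C(C)(C)C
F6 | step 5 | tert-butyl{[(2E,6E)-9-[(2R)-2,8-dimethyl-6-{[tri(propan-2-yl)silyl]oxy}-3,4-dihydro-2H-chromen-2-yl]-2,6-dimethylnona-2,6-dien-1-yl]oxy}dimethylsilane | C/C(=C\CC[C@]1(C)CCc2cc(O[Si](C(C)C)(C(C)C)C(C)C)cc(C)c2O1)CC/C=C(\C)CO[Si](C)(C)C(C)(C)C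
F7 | step 3 | (5E)-6,10-dimethyl-2-methylideneundeca-5,9-dien-1-ol | C/C(=C\CCC(=C)CO)CCC=C(C)C
F8 | step 3 | {(2R)-2-[(3E)-4,8-dimethylnona-3,7-dien-1-yl]oxiran-2-yl}methanol | C/C(=C\CC[C@@]1(CO)CO1)CCC=C(C)C
F9 | step 3 | (2R,5E)-2,6,10-trimethylundeca-5,9-diene-1,2-diol | C/C(=C\CC[C@@](C)(O)CO)CCC=C(C)C
F10 | step 3 | (2R,5E)-2-hydroxy-2,6,10-trimethylundeca-5,9-dien-1-yl 4-methylbenzenesulfonate | C/C(=C\CC[C@@](C)(O)COS(=O)(=O)c1ccc(C)cc1)CCC=C(C)C
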